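**Plan**

- Cuts: the coumarin is opened at O1–C2 and C3=C4 into lactol 11 (a masked salicylaldehyde) and pyranonylacetate 19. With C4 raised to a lactone carbonyl, 11 is cut at the aryl C5–CH2 bond and the lactone C–O bond into benzoic acid 6 and (S)-propylene oxide 7. Fragment 19 is cut at the pyranone O1–C6 and C4–C5 bonds into amide 14 and methyl acetoacetate 15.
- Enabling feature: the C5 arm CH2–CH(OH)–CH3 and carbon C4 sit on the neighbouring benzene carbons C5 and C4a. With C4 as a carboxyl carbon, the atoms C4, C4a, C5, the arm CH2, the carbinol CH and its oxygen form the six-membered ring of a 3-methylisochroman-1-one, and the future C5 is the only free ortho C–H of acid 6.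
- Forward order: the penta-substituted benzene is assembled first (steps 1–3), the isochromanone ring is closed on it (step 4), the dihydropyranone ring is made separately (steps 7–10), and the coumarin pyranone ring closes last when the halves are joined (step 11).
- Stereochemistry: both centres are bought, (S) with epoxide 7 and (R) with methyl (R)-3-hydroxybutanoate 12. No step makes or breaks a bond at either carbon.

Key step: step 4

Remark on the chemistry: lactol 11 is drawn as the ring tautomer with an undefined anomeric centre; it equilibrates with the open hydroxy aldehyde 20, which is the species that condenses in step 11. Aldehyde 1 is taken as a catalogue compound.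

**Route**

Step 1
Reactants: 1 2,4-dimethoxy-3-methylbenzaldehyde
Product: 3 1,3-dimethoxy-2,4-dimethylbenzene, via benzylic alcohol 2 (not isolated)
Conditions: H2 (3 bar), Pd/C (10 wt% Pd), AcOH, cat. HClO4, rt
Reagents that add atoms: none
Why: Catalytic hydrogenolysis of an electron-rich aryl aldehyde should reduce the formyl group to the benzylic alcohol, whose C–O bond is then cleaved under acid because two methoxy groups stabilise the benzylic cation, while the aryl methyl ethers stay inert.

Step 2
Reactants: 3 1,3-dimethoxy-2,4-dimethylbenzene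
Product: 4 1-bromo-2,4-dimethoxy-3,5-dimethylbenzene
Conditions: NBS (1.05 equiv), MeCN, 0 °C to rt
Reagents that add atoms: N-bromosuccinimide, O=C1CCC(=O)N1Br
Why: Electrophilic aromatic bromination should go only to C6, since of the two free ring positions it alone is ortho to one methoxy group and para to the other.

Step 3
Reactants: 4 1-bromo-2,4-dimethoxy-3,5-dimethylbenzene
Product: 6 2,4-dimethoxy-3,5-dimethylbenzoic acid, via aryllithium 5 (not isolated)
Conditions: n-BuLi, THF, −78 °C; CO2 (g), −78 °C to rt; aq. HCl
Reagents that add atoms: carbon dioxide, O=C=O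
Why: Bromine–lithium exchange is fast at −78 °C, the ortho methoxy group stabilises the aryllithium by chelation, and carboxylation of an aryllithium with CO2 is a standard route to benzoic acids.

Step 4
Reactants: 6 2,4-dimethoxy-3,5-dimethylbenzoic acid; 7 (S)-propylene oxide
Product: 9 (3S)-6,8-dimethoxy-3,5,7-trimethylisochroman-1-one, via hydroxy acid 8 (not isolated)
Conditions: Pd(OAc)2 (10 mol%), N-acetyl-L-tert-leucine (30 mol%), KOAc (1 equiv), 7 (3 equiv), (CF3)2CHOH, 75 °C, sealed tube
Reagents that add atoms: none
Why: The potassium carboxylate of 6 binds Pd(OAc)2 and, with the N-acetyl amino acid as internal base, the single ortho C–H is cleaved by concerted metalation–deprotonation to a five-membered palladacycle of divalent palladium, whose aryl–Pd bond opens the coordinated epoxide at its unsubstituted CH2 in a redox-neutral SN2-type step before protonolysis releases hydroxy acid 8 and the catalyst. The closest known reaction type is the carboxylate-directed ortho C–H alkylation of benzoic acids with terminal epoxides under Pd(OAc)2, a mono-N-protected amino acid and a potassium base in hexafluoroisopropanol, which gives 3,4-dihydroisocoumarins in one operation. The one ring formed, the lactone, closes by 6-exo-trig acyl substitution of the secondary hydroxyl of 8 on the carboxyl carbon with loss of water. No stereocentre is created: C3 of 9 is the carbinol carbon of 7, none of whose bonds is broken, so the (S) configuration is carried over as such. The step needs site selectivity on the arene and regioselectivity on the epoxide; the first is fixed by the substrate, since the other ortho position carries OMe, and the second by the steric preference for the primary epoxide carbon. The methyl group beside the reacting C–H retards palladation, which is answered by a raised catalyst loading, excess 7 and a sealed vessel.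

Step 5
Reactants: 9 (3S)-6,8-dimethoxy-3,5,7-trimethylisochroman-1-one
Product: 10 (3S)-6,8-dihydroxy-3,5,7-trimethylisochroman-1-one
Conditions: BBr3 (4 equiv), CH2Cl2, −78 °C to rt; H2O
Reagents that add atoms: none
Why: Lewis-acid cleavage of aryl methyl ethers by BBr3 (bromide removes each methyl group by SN2 from the boron-complexed ether) is a demethylation that dihydroisocoumarin lactones and their C3 stereocentre normally survive at low temperature.

Step 6
Reactants: 10 (3S)-6,8-dihydroxy-3,5,7-trimethylisochroman-1-one
Product: 11 (3S)-3,5,7-trimethylisochromane-1,6,8-triol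
Conditions: i-Bu2AlH (3.5 equiv), CH2Cl2/THF, −78 °C; aq. potassium sodium tartrate (KNaC4H4O6); crude 11 used at once
Reagents that add atoms: none
Why: In this partial reduction of a six-membered lactone to the lactol, two equivalents of i-Bu2AlH are consumed as aluminium phenoxides, a further equivalent delivers one hydride to the chelated carbonyl, and the cyclic aluminium hemiacetal should persist at −78 °C until aqueous work-up.

Step 7
Reactants: 12 methyl (R)-3-hydroxybutanoate
Product: 13 methyl (3R)-3-[(tert-butyldimethylsilyl)oxy]butanoate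
Conditions: TBSCl, imidazole, DMF, rt
Reagents that add atoms: tert-butyldimethylsilyl chloride, CC(C)(C)[Si](C)(C)Cl
Why: Imidazole-promoted silylation of a secondary alcohol masks the hydroxyl against the strong bases of the next two steps without touching the stereocentre.

Step 8
Reactants: 13 methyl (3R)-3-[(tert-butyldimethylsilyl)oxy]butanoate
Product: 14 (3R)-3-[(tert-butyldimethylsilyl)oxy]-N-methoxy-N-methylbutanamide
Conditions: MeNH(OMe)·HCl, i-PrMgCl, THF, −20 °C to 0 °C
Reagents that add atoms: N,O-dimethylhydroxylamine hydrochloride, CNOC.Cl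
Why: Aminolysis of the ester by the chloromagnesium amide of N,O-dimethylhydroxylamine should give the N-methoxy-N-methylamide at low temperature, before β-elimination of the silyloxy group can compete.

Step 9
Reactants: 14 (3R)-3-[(tert-butyldimethylsilyl)oxy]-N-methoxy-N-methylbutanamide; 15 methyl acetoacetate
Product: 17 methyl (7R)-7-[(tert-butyldimethylsilyl)oxy]-3,5-dioxooctanoate, via acetoacetate dianion 16 (not isolated)
Conditions: 15 (2 equiv), LiN(i-Pr)2 (4.2 equiv), THF, 0 °C; add 14, −78 °C to 0 °C; cold 1 M HCl
Reagents that add atoms: none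
Why: In this γ-acylation of an acetoacetate dianion (Claisen-type condensation) the terminal carbanion of 16 is the more nucleophilic site and the chelated tetrahedral adduct of the N-methoxy-N-methylamide prevents a second addition.

Step 10
Reactants: 17 methyl (7R)-7-[(tert-butyldimethylsilyl)oxy]-3,5-dioxooctanoate
Product: 19 methyl 2-[(2R)-2-methyl-4-oxo-3,4-dihydro-2H-pyran-6-yl]acetate, via hydroxy diketo ester 18 (not isolated)
Conditions: aq. HF (48%), MeCN, 0 °C to rt
Reagents that add atoms: none
Why: Acid desilylation frees the δ-hydroxyl, which adds to the C3 ketone as a six-membered hemiketal that dehydrates to the conjugated 2,3-dihydro-4H-pyran-4-one (cyclodehydration of a δ-hydroxy-β-diketone), and because the C–O bond at the stereocentre stays intact the (R) configuration is retained.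

Step 11
Reactants: 11 (3S)-3,5,7-trimethylisochromane-1,6,8-triol; 19 methyl 2-[(2R)-2-methyl-4-oxo-3,4-dihydro-2H-pyran-6-yl]acetate
Product: 22 7-hydroxy-5-[(2S)-2-hydroxypropyl]-6,8-dimethyl-3-[(2R)-2-methyl-4-oxo-3,4-dihydro-2H-pyran-6-yl]-2H-chromen-2-one, via open-chain aldehyde 20 (not isolated), via benzylidene ester 21 (not isolated)
Conditions: piperidine (20 mol%), AcOH (20 mol%), EtOH, 4 Å sieves, 40–50 °C
Reagents that add atoms: none
Why: Knoevenagel condensation followed by lactonisation (the classical coumarin synthesis from a salicylaldehyde and an activated acetate) should take place at the methylene between the ester and the vinylogous ketone of 19 with aldehyde 20 drawn from the lactol equilibrium, and closure of the ortho phenol onto the ester with loss of methanol makes the sequence irreversible without forming or touching a stereocentre.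

**Compound list**

1 | 2,4-dimethoxy-3-methylbenzaldehyde | O=Cc1ccc(OC)c(C)c1OC | starting material
2 | (2,4-dimethoxy-3-methylphenyl)methanol (formed in situ) | OCc1ccc(OC)c(C)c1OC | intermediate
3 | 1,3-dimethoxy-2,4-dimethylbenzene | Cc1ccc(OC)c(C)c1OC | intermediate
4 | 1-bromo-2,4-dimethoxy-3,5-dimethylbenzene | Cc1cc(Br)c(OC)c(C)c1OC | intermediate
5 | (2,4-dimethoxy-3,5-dimethylphenyl)lithium (formed in situ) | [Li]c1cc(C)c(OC)c(C)c1OC | intermediate
6 | 2,4-dimethoxy-3,5-dimethylbenzoic acid | OC(=O)c1cc(C)c(OC)c(C)c1OC | intermediate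
7 | (S)-propylene oxide | C[C@H]1CO1 | starting material
8 | 2-[(2S)-2-hydroxypropyl]-4,6-dimethoxy-3,5-dimethylbenzoic acid (formed in situ) | C[C@H](O)Cc1c(C)c(OC)c(C)c(OC)c1C(=O)O | intermediate
9 | (3S)-6,8-dimethoxy-3,5,7-trimethylisochroman-1-one | C[C@H]1Cc2c(C)c(OC)c(C)c(OC)c2C(=O)O1 | intermediate
10 | (3S)-6,8-dihydroxy-3,5,7-trimethylisochroman-1-one | C[C@H]1Cc2c(C)c(O)c(C)c(O)c2C(=O)O1 | intermediate
11 | (3S)-3,5,7-trimethylisochromane-1,6,8-triol (lactol; both C1 epimers) | C[C@H]1Cc2c(C)c(O)c(C)c(O)c2C(O)O1 | intermediate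
12 | methyl (R)-3-hydroxybutanoate | C[C@@H](O)CC(=O)OC | starting material
13 | methyl (3R)-3-[(tert-butyldimethylsilyl)oxy]butanoate | C[C@@H](O[Si](C)(C)C(C)(C)C)CC(=O)OC | intermediate
14 | (3R)-3-[(tert-butyldimethylsilyl)oxy]-N-methoxy-N-methylbutanamide | C[C@@H](O[Si](C)(C)C(C)(C)C)CC(=O)N(C)OC | intermediate
15 | methyl acetoacetate | CC(=O)CC(=O)OC | starting material
16 | dilithium dianion of methyl acetoacetate (formed in situ) | [CH2-]C(=O)[CH-]C(=O)OC.[Li+].[Li+] | intermediate
17 | methyl (7R)-7-[(tert-butyldimethylsilyl)oxy]-3,5-dioxooctanoate | C[C@@H](O[Si](C)(C)C(C)(C)C)CC(=O)CC(=O)CC(=O)OC | intermediate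
18 | methyl (7R)-7-hydroxy-3,5-dioxooctanoate (formed in situ) | C[C@@H](O)CC(=O)CC(=O)CC(=O)OC | intermediate
19 | methyl 2-[(2R)-2-methyl-4-oxo-3,4-dihydro-2H-pyran-6-yl]acetate | COC(=O)CC1=CC(=O)C[C@@H](C)O1 | intermediate
20 | 2,4-dihydroxy-6-[(2S)-2-hydroxypropyl]-3,5-dimethylbenzaldehyde (open tautomer of 11; formed in situ) | C[C@H](O)Cc1c(C)c(O)c(C)c(O)c1C=O | intermediate
21 | methyl 3-{2,4-dihydroxy-6-[(2S)-2-hydroxypropyl]-3,5-dimethylphenyl}-2-[(2R)-2-methyl-4-oxo-3,4-dihydro-2H-pyran-6-yl]prop-2-enoate (formed in situ) | COC(=O)C(=Cc1c(O)c(C)c(O)c(C)c1C[C@H](C)O)C1=CC(=O)C[C@@H](C)O1 | intermediate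
22 | 7-hydroxy-5-[(2S)-2-hydroxypropyl]-6,8-dimethyl-3-[(2R)-2-methyl-4-oxo-3,4-dihydro-2H-pyran-6-yl]-2H-chromen-2-one | Cc1c(O)c(C)c2oc(=O)c(C3=CC(=O)C[C@@H](C)O3)cc2c1C[C@H](C)O | target

**Step count and risks**

Total: 11 steps. Longest linear sequence: 7 steps (steps 1–6 and 11, from aldehyde 1). The pyranone branch is 4 steps (7–10) and joins in step 11.

Steps most likely to fail:

1. Step 4. Palladation of a C–H bond that has a methyl neighbour may be so slow that catalyst decay and solvolysis of the epoxide by the fluorinated alcohol outrun alkylation. The fallback replaces catalytic C–H activation by stoichiometric directed ortho-metalation and sets out from acid 6. (COCl)2 with cat. DMF should give 2,4-dimethoxy-3,5-dimethylbenzoyl chloride F1, and Et2NH then gives N,N-diethyl-2,4-dimethoxy-3,5-dimethylbenzamide F2. Treatment with s-BuLi/TMEDA in THF at −78 °C should lithiate the only position ortho to the amide, giving N,N-diethyl-2-lithio-4,6-dimethoxy-3,5-dimethylbenzamide F3. Opening of epoxide 7 at its CH2 in the presence of BF3·OEt2 at −78 °C should give N,N-diethyl-2-[(2S)-2-hydroxypropyl]-4,6-dimethoxy-3,5-dimethylbenzamide F4. Heating F4 with TsOH in toluene should expel diethylamine by neighbouring-hydroxyl lactonisation, and the sequence rejoins the route at lactone 9.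

2. Step 6. Hydride transfer to a lactone that carries two aluminium phenoxides may stall at −78 °C. On warming, the aluminium hemiacetal may collapse and over-reduce through a quinone methide to the benzylic alcohol or methyl stage. The fallback masks the phenols and sets out from diphenol 10. TBSOTf and 2,6-lutidine in CH2Cl2 should give (3S)-6,8-bis[(tert-butyldimethylsilyl)oxy]-3,5,7-trimethylisochroman-1-one F5. i-Bu2AlH (1.1 equiv) at −78 °C should then reduce this neutral lactone to (3S)-6,8-bis[(tert-butyldimethylsilyl)oxy]-3,5,7-trimethylisochroman-1-ol F6. Bu4NF buffered with AcOH in THF at 0 °C removes both silyl groups, and the sequence rejoins at lactol 11.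

3. Step 11. The amine base may open the dihydropyranone by retro-oxa-Michael reaction and reclose it, eroding the (R) centre, or the nucleophile may react through a pyranone ring carbon instead of the exocyclic methylene. The fallback builds the pyranone last, under acid, and sets out from lactol 11.
   - Knoevenagel condensation–lactonisation of 11 with methyl acetoacetate 15 (piperidine/AcOH, EtOH) should give 3-acetyl-7-hydroxy-5-[(2S)-2-hydroxypropyl]-6,8-dimethyl-2H-chromen-2-one F7.
   - TBSOTf/2,6-lutidine protects both hydroxyls as 3-acetyl-7-[(tert-butyldimethylsilyl)oxy]-5-{(2S)-2-[(tert-butyldimethylsilyl)oxy]propyl}-6,8-dimethyl-2H-chromen-2-one F8.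
   - LiN(SiMe3)2 in THF at −78 °C forms the lithium enolate of the acetyl group F9.
   - C-acylation of F9 with amide 14 should give 7-[(tert-butyldimethylsilyl)oxy]-5-{(2S)-2-[(tert-butyldimethylsilyl)oxy]propyl}-3-{(5R)-5-[(tert-butyldimethylsilyl)oxy]-3-oxohexanoyl}-6,8-dimethyl-2H-chromen-2-one F10.
   - Aqueous HF in MeCN removes the three silyl groups to give 7-hydroxy-3-[(5R)-5-hydroxy-3-oxohexanoyl]-5-[(2S)-2-hydroxypropyl]-6,8-dimethyl-2H-chromen-2-one F11, which cyclodehydrates in the same acid, and the sequence rejoins at target 22.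

**Further compounds**

F1 | step 4 | 2,4-dimethoxy-3,5-dimethylbenzoyl chloride | ClC(=O)c1cc(C)c(OC)c(C)c1OC
F2 | step 4 | N,N-diethyl-2,4-dimethoxy-3,5-dimethylbenzamide | CCN(CC)C(=O)c1cc(C)c(OC)c(C)c1OC
F3 | step 4 | N,N-diethyl-2-lithio-4,6-dimethoxy-3,5-dimethylbenzamide | CCN(CC)C(=O)c1c([Li])c(C)c(OC)c(C)c1OC
F4 | step 4 | N,N-diethyl-2-[(2S)-2-hydroxypropyl]-4,6-dimethoxy-3,5-dimethylbenzamide | CCN(CC)C(=O)c1c(C[C@H](C)O)c(C)c(OC)c(C)c1OC
F5 | step 6 | (3S)-6,8-bis[(tert-butyldimethylsilyl)oxy]-3,5,7-trimethylisochroman-1-one | C[C@H]1Cc2c(C)c(O[Si](C)(C)C(C)(C)C)c(C)c(O[Si](C)(C)C(C)(C)C)c2C(=O)O1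
F6 | step 6 | (3S)-6,8-bis[(tert-butyldimethylsilyl)oxy]-3,5,7-trimethylisochroman-1-ol | C[C@H]1Cc2c(C)c(O[Si](C)(C)C(C)(C)C)c(C)c(O[Si](C)(C)C(C)(C)C)c2C(O)O1
F7 | step 11 | 3-acetyl-7-hydroxy-5-[(2S)-2-hydroxypropyl]-6,8-dimethyl-2H-chromen-2-one | CC(=O)c1cc2c(C[C@H](C)O)c(C)c(O)c(C)c2oc1=O
F8 | step 11 | 3-acetyl-7-[(tert-butyldimethylsilyl)oxy]-5-{(2S)-2-[(tert-butyldimethylsilyl)oxy]propyl}-6,8-dimethyl-2H-chromen-2-one | CC(=O)c1cc2c(C[C@H](C)O[Si](C)(C)C(C)(C)C)c(C)c(O[Si](C)(C)C(C)(C)C)c(C)c2oc1=O
F9 | step 11 | lithium enolate of F8 | C=C(O[Li])c1cc2c(C[C@H](C)O[Si](C)(C)C(C)(C)C)c(C)c(O[Si](C)(C)C(C)(C)C)c(C)c2oc1=O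
F10 | step 11 | 7-[(tert-butyldimethylsilyl)oxy]-5-{(2S)-2-[(tert-butyldimethylsilyl)oxy]propyl}-3-{(5R)-5-[(tert-butyldimethylsilyl)oxy]-3-oxohexanoyl}-6,8-dimethyl-2H-chromen-2-one | C[C@@H](O[Si](C)(C)C(C)(C)C)CC(=O)CC(=O)c1cc2c(C[C@H](C)O[Si](C)(C)C(C)(C)C)c(C)c(O[Si](C)(C)C(C)(C)C)c(C)c2oc1=O
F11 | step 11 | 7-hydroxy-3-[(5R)-5-hydroxy-3-oxohexanoyl]-5-[(2S)-2-hydroxypropyl]-6,8-dimethyl-2H-chromen-2-one | C[C@@H](O)CC(=O)CC(=O)c1cc2c(C[C@H](C)O)c(C)c(O)c(C)c2oc1=O
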